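**Retrosynthetic overview**

1. Ring names: A = formyl-bearing benzene, B = hexasubstituted benzene, C = seven-membered lactone–ether (depsidone) ring, D = 2,2-dimethylpyran-4-one ring fused to B.
2. Last disconnection, one operation: ring D is cut at aryl C–C(=O) and at O–C(CH3)2 (C5 unit = 3-methylbut-2-enoic acid) and ring C at the lactone C(=O)–O bond. This leads back to an open diaryl ether hydroquinone acid.
3. Enabling feature: before ring D exists, ring B has a single C–H carbon. It lies between the methyl-bearing carbon and a carbon with a free phenol O, and it is para to the diaryl-ether O. This adjacent C–H/O–H pair is a C,O-bis-nucleophile that matches C1 and C3 of the acid, while ring A is switched off by its formyl and carboxyl carbons.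
4. Diaryl ether O–C(ring B) bond: ring B is raised to the quinone level, so that the weakly nucleophilic, chelated ring-A phenol can displace bromide from a bromomethoxyquinone. The neighbouring OMe later blocks the wrong lactone and is removed last.
5. Ring order: A and B are bought as benzenes (orsellinic acid, 4,5-dimethoxy-2-methylbenzaldehyde), then C, then D.

Key step: step 8

Remark: the target has no stereocentre and no stereogenic double bond, so no SMILES carries a stereo descriptor and no step needs stereocontrol.

**Step 1**
Reactants: 1 orsellinic acid (2,4-dihydroxy-6-methylbenzoic acid)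
Product: 2 benzyl 4-(benzyloxy)-2-hydroxy-6-methylbenzoate
Conditions: BnBr (2.2 equiv), K2CO3, DMF, rt
Reagents that add atoms: benzyl bromide, BrCc1ccccc1
Why: Williamson-type O-alkylation, in which the carboxylate and the unchelated 4-OH are benzylated while the 2-OH, held in a hydrogen bond to the ester carbonyl, stays free for the later ether formation.

**Step 2**
Reactants: 2 benzyl 4-(benzyloxy)-2-hydroxy-6-methylbenzoate
Product: 3 benzyl 4-(benzyloxy)-3-formyl-2-hydroxy-6-methylbenzoate
Conditions: MgCl2 (anhydrous), Et3N, (CH2O)n, MeCN, reflux; then 1 M HCl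
Reagents that add atoms: paraformaldehyde (reacts as formaldehyde), C=O
Why: Casnati–Skattebøl ortho-formylation, in which the magnesium phenoxide delivers formaldehyde only ortho to the free OH; the sole free ortho carbon lies between OH and OBn, so the formyl group can enter at one site only (a second formaldehyde accepts the hydride).

**Step 3**
Reactants: 4 4,5-dimethoxy-2-methylbenzaldehyde
Product: 6 4,5-dimethoxy-2-methylphenol, via aryl formate 5 (not isolated)
Conditions: mCPBA, CH2Cl2, 0 °C to rt; then K2CO3 (cat.), MeOH, rt
Reagents that add atoms: mCPBA, OOC(=O)c1cccc(Cl)c1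
Why: Baeyer–Villiger (Dakin-type) oxidation, in which the electron-rich aryl group (para-OMe) migrates to oxygen to give formate 5, which methanolysis cleaves to the phenol.

**Step 4**
Reactants: 6 4,5-dimethoxy-2-methylphenol
Product: 7 2-bromo-3,4-dimethoxy-6-methylphenol
Conditions: NBS (1.0 equiv), CH2Cl2, −40 °C to 0 °C
Reagents that add atoms: N-bromosuccinimide, O=C1CCC(=O)N1Br
Why: Electrophilic aromatic bromination, directed to the only free carbon ortho to the phenol OH, which is also ortho to a methoxy group and so doubly activated, whereas the other C–H is meta to the OH.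

**Step 5**
Reactants: 7 2-bromo-3,4-dimethoxy-6-methylphenol
Product: 8 3-bromo-2-methoxy-5-methyl-1,4-benzoquinone
Conditions: PhI(OAc)2, MeCN–H2O, 0 °C
Reagents that add atoms: water, O
Why: Hypervalent-iodine oxidative demethylation of a 4-methoxyphenol, in which water adds to the phenoxenium ion at the para carbon that bears OMe and loss of methanol gives the p-quinone; ring B thereby becomes electrophilic, with bromine on the carbon that must carry the ether oxygen.

**Step 6**
Reactants: 3 benzyl 4-(benzyloxy)-3-formyl-2-hydroxy-6-methylbenzoate; 8 3-bromo-2-methoxy-5-methyl-1,4-benzoquinone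
Product: 9 benzyl 4-(benzyloxy)-3-formyl-2-[(2-methoxy-5-methyl-3,6-dioxocyclohexa-1,4-dien-1-yl)oxy]-6-methylbenzoate
Conditions: NaH (1.0 equiv), THF–DMF, 0 °C; then 8, −20 °C to rt
Reagents that add atoms: none
Why: Addition–elimination of a phenoxide on a bromo-1,4-benzoquinone, favoured at the bromine-bearing carbon because it is β to the quinone carbonyl that is not deactivated as a vinylogous ester by the OMe group, and because it is the only site where addition ends in irreversible loss of a leaving group.

**Step 7**
Reactants: 9 benzyl 4-(benzyloxy)-3-formyl-2-[(2-methoxy-5-methyl-3,6-dioxocyclohexa-1,4-dien-1-yl)oxy]-6-methylbenzoate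
Product: 10 2-(2,5-dihydroxy-6-methoxy-3-methylphenoxy)-3-formyl-4-hydroxy-6-methylbenzoic acid
Conditions: H2 (1 atm), 10% Pd/C, EtOAc, rt; filtered under argon and used directly
Reagents that add atoms: none
Why: Catalytic hydrogenation and hydrogenolysis in one operation reduce the quinone to the hydroquinone and cleave the benzyl ether and benzyl ester, while the doubly ortho-oxygenated, hydrogen-bonded aldehyde is reduced much more slowly.

**Step 8**
Reactants: 10 2-(2,5-dihydroxy-6-methoxy-3-methylphenoxy)-3-formyl-4-hydroxy-6-methylbenzoic acid; 11 3-methylbut-2-enoic acid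
Product: 14 target O-methyl ether (rings A–D complete; ring-B phenol still masked as OMe), via depsidone phenol 12 (not isolated), via ortho-hydroxyaryl enone 13 (not isolated)
Conditions: Eaton's reagent (P2O5/MeSO3H), rt; then 11 (2 equiv), 60 °C; ice–water
Reagents that add atoms: none
Why: In stage 1 P2O5/MeSO3H converts the di-ortho-substituted acid of 10 into its acyl mesylate/acylium ion, which is trapped by the only hydroxyl ortho to the diaryl-ether oxygen and closes ring C as lactone 12 (7-exo-trig acyl substitution, the known dehydrative lactonisation of 2-(2-hydroxyaryloxy)benzoic acids); the second ortho oxygen is blocked as OMe and both ortho carbons are substituted, so neither the isomeric lactone nor a xanthone can arise. In stage 2 the same medium ionises 11 to the 3-methylbut-2-enoyl cation, which acylates ring B of 12 at its single C–H, either directly or by O-acylation of the neighbouring phenol and Fries shift, to give enone 13. The phenol oxygen next to the new ketone then adds to the protonated β,β-dimethyl enone (6-endo-trig oxa-Michael addition), which closes ring D last and creates the quaternary C(CH3)2 carbon; no stereocentre is formed. The closest known reaction is the one-pot Friedel–Crafts acylation/oxa-Michael synthesis of 2,2-dimethylchroman-4-ones from resorcinols or pyrogallol and 3-methylbut-2-enoic acid in Eaton's reagent or polyphosphoric acid. Site selectivity between rings B and A is secured by the substrate: the ring-B C–H is ortho to OH, para to the ether oxygen and ortho to methyl, whereas the only C–H of ring A sits on a ring that carries the formyl and lactone carbonyl groups. Mode selectivity (acylation rather than tert-alkylation to a 4,4-dimethylchroman-2-one) is favoured by the flanking ring-B methyl group, which tolerates a planar acyl carbon but not a quaternary carbon next to it, and the staged addition of 11 ensures that ring C is closed before ring D.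

**Step 9**
Reactants: 14 target O-methyl ether
Product: 15 target CNP0271978.0 (4-formyl-3-hydroxy-1-methyl depsidone whose ring B carries 9-methyl, 6-hydroxy and a 7,8-fused 2,2-dimethyl-2,3-dihydropyran-4-one, O on C7 and C=O on C8)
Conditions: BCl3, CH2Cl2, −10 °C to rt; then H2O
Reagents that add atoms: none
Why: Lewis-acid ether cleavage, in which BCl3 preferentially attacks an aryl methyl ether that is flanked by two oxygen substituents and twisted out of the ring plane (here the only O-methyl group left), while lactone and aldehyde persist and any reversible opening of the tertiary C–O bond of ring D is undone by the same oxa-Michael addition on work-up.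

**Compound list**

1 | orsellinic acid (2,4-dihydroxy-6-methylbenzoic acid) | Cc1cc(O)cc(O)c1C(=O)O | starting material
2 | benzyl 4-(benzyloxy)-2-hydroxy-6-methylbenzoate | Cc1cc(OCc2ccccc2)cc(O)c1C(=O)OCc1ccccc1 | intermediate
3 | benzyl 4-(benzyloxy)-3-formyl-2-hydroxy-6-methylbenzoate | Cc1cc(OCc2ccccc2)c(C=O)c(O)c1C(=O)OCc1ccccc1 | intermediate
4 | 4,5-dimethoxy-2-methylbenzaldehyde | Cc1cc(OC)c(OC)cc1C=O | starting material
5 | 4,5-dimethoxy-2-methylphenyl formate | Cc1cc(OC)c(OC)cc1OC=O | intermediate
6 | 4,5-dimethoxy-2-methylphenol | Cc1cc(OC)c(OC)cc1O | intermediate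
7 | 2-bromo-3,4-dimethoxy-6-methylphenol | Cc1cc(OC)c(OC)c(Br)c1O | intermediate
8 | 3-bromo-2-methoxy-5-methyl-1,4-benzoquinone | CC1=CC(=O)C(OC)=C(Br)C1=O | intermediate
9 | benzyl 4-(benzyloxy)-3-formyl-2-[(2-methoxy-5-methyl-3,6-dioxocyclohexa-1,4-dien-1-yl)oxy]-6-methylbenzoate | Cc1cc(OCc2ccccc2)c(C=O)c(OC2=C(OC)C(=O)C=C(C)C2=O)c1C(=O)OCc1ccccc1 | intermediate
10 | 2-(2,5-dihydroxy-6-methoxy-3-methylphenoxy)-3-formyl-4-hydroxy-6-methylbenzoic acid | Cc1cc(O)c(C=O)c(Oc2c(O)c(C)cc(O)c2OC)c1C(=O)O | intermediate
11 | 3-methylbut-2-enoic acid | CC(C)=CC(=O)O | starting material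
12 | 3,7-dihydroxy-6-methoxy-1,9-dimethyl-11-oxo-11H-dibenzo[b,e][1,4]dioxepine-4-carbaldehyde | Cc1cc(O)c(C=O)c2c1C(=O)Oc1c(C)cc(O)c(OC)c1O2 | intermediate
13 | 3,7-dihydroxy-6-methoxy-1,9-dimethyl-8-(3-methylbut-2-enoyl)-11-oxo-11H-dibenzo[b,e][1,4]dioxepine-4-carbaldehyde | Cc1cc(O)c(C=O)c2c1C(=O)Oc1c(C)c(C(=O)C=C(C)C)c(O)c(OC)c1O2 | intermediate
14 | target O-methyl ether (pyranone-fused depsidone with ring-B OMe in place of OH) | Cc1cc(O)c(C=O)c2c1C(=O)Oc1c(C)c3c(c(OC)c1O2)OC(C)(C)CC3=O | intermediate
15 | CNP0271978.0 | Cc1cc(O)c(C=O)c2c1C(=O)Oc1c(C)c3c(c(O)c1O2)OC(C)(C)CC3=O | target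

**Step count**

Total step count: 9. Longest linear sequence: 7 steps (4 to 15, steps 3–9).

**Steps most likely to fail**

**Step 8.**
- What may go wrong: in the strong acid the ring-A aldehyde may condense with the electron-rich ring B of a second molecule. The acid may lose CO2 before it lactonises. The C5 unit may alkylate instead of acylate.
- Fallback (sets out from 10, returns at 14): the two ring closures are separated and the C–C bond is made by a neutral, tethered acyl shift.
- Trifluoroacetic anhydride in toluene closes ring C, and 12 is isolated.
- 3-Methylbut-2-enoyl chloride/pyridine acylates the ring-B phenol to give the aryl 3-methylbut-2-enoate F1. The ring-A phenol is hydrogen-bonded to the aldehyde and reacts more slowly.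
- Irradiation at about 300 nm in acetonitrile brings about a photo-Fries 1,3-acyl shift to the only free ortho carbon and gives 13. The lactone aryl ester has no free ortho or para carbon and can only recombine.
- Sodium acetate in ethanol completes the oxa-Michael closure to 14.

**Step 6.**
- What may go wrong: the doubly chelated, hindered phenoxide may react too slowly. This would leave room for Michael addition at the unsubstituted quinone carbon followed by redox exchange, or for base-induced self-condensation of the methylquinone.
- Fallback (sets out from 3 and 7, returns at 15): the ester tether is made first and the ether bond is closed within the molecule.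
- Hydrogenolysis of 3 (H2, Pd/C, EtOAc) gives haematommic acid F2.
- Trifluoroacetic anhydride in toluene couples it with bromophenol 7 to the depside F3.
- An intramolecular copper-catalysed Ullmann ether synthesis (CuI, N,N-dimethylglycine, Cs2CO3, dioxane, heat) between the ring-A 2-OH and the C–Br carbon closes ring C to the dimethoxy depsidone F4.
- BBr3 in CH2Cl2 removes both methyl groups to give the catechol depsidone F5.
- Annulation of F5 with 11, as in stage 2 of step 8, closes ring D last and gives 15 directly.

**Step 2.**
- What may go wrong: the chelated, electron-poor phenol may form its magnesium phenoxide reluctantly. Hydroxymethylation at the crowded carbon between OH and OBn may then stall.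
- Fallback (sets out from 1, returns at 3): formylation is done before the phenol is protected.
- Benzyl bromide (1 equiv) and KHCO3 in DMF give benzyl orsellinate F6.
- Vilsmeier–Haack or Gattermann formylation takes place at the carbon between the two hydroxyl groups and gives benzyl haematommate F7.
- Benzyl bromide (1 equiv) and K2CO3 in acetone alkylate the less hindered 4-OH selectively to give 3.

**Further compounds**

F1 | step 8 | 4-formyl-3-hydroxy-6-methoxy-1,9-dimethyl-11-oxo-11H-dibenzo[b,e][1,4]dioxepin-7-yl 3-methylbut-2-enoate | Cc1cc(O)c(C=O)c2c1C(=O)Oc1c(C)cc(OC(=O)C=C(C)C)c(OC)c1O2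
F2 | step 6 | haematommic acid (3-formyl-2,4-dihydroxy-6-methylbenzoic acid) | Cc1cc(O)c(C=O)c(O)c1C(=O)O
F3 | step 6 | 2-bromo-3,4-dimethoxy-6-methylphenyl 3-formyl-2,4-dihydroxy-6-methylbenzoate | Cc1cc(O)c(C=O)c(O)c1C(=O)Oc1c(C)cc(OC)c(OC)c1Br
F4 | step 6 | 3-hydroxy-6,7-dimethoxy-1,9-dimethyl-11-oxo-11H-dibenzo[b,e][1,4]dioxepine-4-carbaldehyde | Cc1cc(O)c(C=O)c2c1C(=O)Oc1c(C)cc(OC)c(OC)c1O2
F5 | step 6 | 3,6,7-trihydroxy-1,9-dimethyl-11-oxo-11H-dibenzo[b,e][1,4]dioxepine-4-carbaldehyde | Cc1cc(O)c(C=O)c2c1C(=O)Oc1c(C)cc(O)c(O)c1O2
F6 | step 2 | benzyl 2,4-dihydroxy-6-methylbenzoate | Cc1cc(O)cc(O)c1C(=O)OCc1ccccc1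
F7 | step 2 | benzyl 3-formyl-2,4-dihydroxy-6-methylbenzoate | Cc1cc(O)c(C=O)c(O)c1C(=O)OCc1ccccc1
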